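## Analysis of the target

Heavy atoms are numbered along the SMILES string: C1–C3 isopropenyl, C4, C5, spiro C6, C7, C8, C9 with methyls C10 and C11, O12, C13(=O14), C15 with methyl C16, C17(=O18), C19(=O20), O21, C22, C23(=O24), C25 with C26 and C27. The molecule is built from a δ-lactone (ring A: C4, C5, C6, C19, O21, C22), a cyclopentanone (ring B: C6, C7, C8, C15, C17) and a γ-lactone (ring C: C8, C9, O12, C13, C15). Rings A and B are spiro-linked at C6, and rings B and C are cis-fused along C8–C15.

There are five stereocentres, 4S, 6R, 8R, 15R and 22S. C6 and C15 are quaternary, flank the ketone C17, and each also carries a lactone carbonyl. H8 and the C16 methyl are syn. At C6 the carbonyl C19 lies on the face of ring B that carries C16 and H8 (the convex face of the B/C bicycle), and C5 lies on the face of ring C. On ring A the isopropenyl group at C4 and the isobutyryl group at C22 are cis.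

The ketone C17 belongs to two 1,3-dicarbonyl units that cannot be enolised, so nucleophilic bases can open it by retro-Claisen cleavage. C22 is α to the ketone C23 and bears an acyloxy group, so it is epimerisable. The isopropenyl group is sensitive to acid, to electrophilic oxidants and to radicals. The difficulty is the compact quaternary–ketone–quaternary array C15–C17–C6 and the correlation of the remote C4/C22 pair with the bicycle.

The strategy rests on one feature: C15 is the α-carbon of C17 and bears C13, whose oxygen O12 sits on the gem-dimethyl carbon C9, itself attached to the neighbouring C8. A carbonate derivative on the C9 oxygen is therefore held within reach of the C15 enolate. Forming C13–C15 then closes ring C and creates the quaternary carbon with a configuration dictated by C8.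

## Retrosynthetic reasoning

**C23 oxidation level (28 ⇐ 27 ⇐ 26).** No skeletal bond is cut. The α-acyloxy ketone is the most fragile part of 28, so it is unveiled last, by oxidation of carbinol 27, which comes from silyl ether 26. C22 then stays a non-enolisable carbinol carbon through every basic step. The C23 carbinol centre also serves as a temporary control element before it is erased.

**C6–C19 (26 ⇐ 24 ⇐ 23 + 5).** The bond between the spiro carbon and the ring A lactone carbonyl is cut. Forward, the C22 hydroxyl of 23 is converted with 5 into the imidazole-1-carboxylate 24, and the enolate 25 at C6 (the only enolisable carbon) is acylated intramolecularly. This closes ring A and sets C6. The cut is placed here and not at C5–C6 because the group that enters last arrives on the convex face of the bicycle, and in 28 that group is C19. The reverse order would put C5 there.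

**C5–C6 (23 ⇐ 22 ⇐ 8 + 20).** Cutting the ring A methylene from C6 divides the target into the bicyclic keto-lactone 8 and the acyclic triflate 20, which carries C4, C22 and C23. Forward, the single enolate 21 of 8 is alkylated. The configuration created at C6 is of no consequence because the carbon is enolised again in the spiro closure.

**C13–C15 (8 ⇐ 6).** This is the central disconnection. Cutting the lactone carbonyl from the quaternary carbon leads to the cyclopentanone 6, which has a tertiary imidazole-1-carboxylate on C9. Forward, the more substituted enolate 7 attacks the tethered carbonyl, so one operation gives ring C, the 1,3-dicarbonyl unit and the quaternary stereocentre. The tether from C8 allows only the cis fusion, so C15 need not be controlled beforehand.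

**C9–O, C9 carbinol and C8–C2′ (6 ⇐ 4 + 5; 4 ⇐ 3; 3 ⇐ 1 + 2).** The carbonate derivative comes from tertiary alcohol 4 and 5. The alcohol comes from Markovnikov hydration of the isopropenyl group of 3. The isopropenyl group is attached by asymmetric conjugate addition of 2 to enone 1. This addition sets C8, the only stereocentre of the bicycle that has to be introduced by a reagent.

**C4–C22 (20 ⇐ 19 ⇐ 18 ⇐ 17 ⇐ 15 + 11; 15 ⇐ 12 + 13; 11 ⇐ 10 ⇐ 9).** The cis relationship on ring A corresponds to a syn aldol relationship in the open chain. The C4–C22 bond is therefore cut to the dienolate 16 of imide 15 (from 12 and 13) and the α-silyloxy aldehyde 11 (from hydroxy ester 9 via 10). Silylation of the aldol hydroxyl (18), reductive removal of the auxiliary (19) and triflation give 20.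

## Alternatives that were turned down

**Alternative 1:** Ring A is traced back to a carbocycle by cutting O21–C22. The cis-2,3-disubstituted cyclopentanone A2 would be oxidised with a peracid (Baeyer–Villiger oxidation). The more substituted α-carbon C22 migrates from C19 to oxygen with retention, giving the ring A lactone A1 with the C23 carbinol silylated.
- For: the regiochemistry (methine before methylene) and the retention at C22 are fully predictable, so on the C22–O21 bond this route is at least as reliable as the aldol used here. A1 already holds C19 and an enolisable C6.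
- Against: in A2 the stereocentre C22 is α to the ketone and cis to its neighbour, so it is epimerisable towards the trans isomer. The peracid also competes for the electron-rich isopropenyl group, which would have to be masked. The real problem is untouched: rings B and C and both quaternary carbons would still have to be built on the enolate of A1 by two C–C bond formations at C6, steered only by the 1,3-related C4 substituent of a flexible lactone.
- Comparison: the chosen route takes the cis relationship from an acyclic syn aldol adduct that is never exposed to enolisation, and it forms C6 under the control of the rigid bicycle 8.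

**Alternative 2:** Rings B and C are cut together at C8–C15 and C9–O12. The α-methyl β-keto ester A4, with a prenyl group on the spiro carbon, would be oxidised by trivalent manganese regenerated at the anode from a catalytic divalent manganese salt. The C15 radical adds 5-exo to the prenyl group (ring B). The C9 radical is oxidised to the cation and captured by the ester carbonyl (ring C), giving A3, the target with C23 as its dioxolane.
- For: two rings and both ring-fusion stereocentres form in one late, convergent step, with electricity as the oxidant. In step economy at the ring B/C stage this is clearly stronger than the chosen route.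
- Against: the relation of the new C8/C15 pair to the existing spiro centre depends only on the chair or boat preference of a 5-exo transition state at a quaternary carbon. The isopropenyl group on ring A is a second acceptor for the electrophilic radical and a second site for the oxidant. A4 requires the quaternary C6 to be set on a monocyclic lactone. The dioxolane of a hindered α-acyloxy ketone must finally be removed with acid next to the isopropenyl group.
- Comparison: the chosen route gives up step economy, but each stereocentre follows from a geometric constraint (cis fusion for C15, convex face for C6) and no radical is generated in the presence of the isopropenyl group.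

**Alternative 3:** Ring C is cut at C8–C9 and O12–C13. The ketyl radical of propan-2-ol A7 would add to the β-carbon of methyl 5-oxocyclopent-1-ene-1-carboxylate A6 held by a chiral Lewis acid. The tertiary hydroxyl then lactonises onto the ester, giving the cis-fused keto-lactone A5 without the C15 methyl. Methylation would give 8.
- For: two steps to 8 instead of four. A7 delivers C9, both methyl groups and O12 at once. The quaternary carbon would come from methylation of an acidic β-keto lactone, which is safer than the key step chosen here; on this point the alternative is stronger.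
- Against: the absolute configuration of the whole synthesis would rest on an enantioselective addition of an α-hydroxyalkyl radical to a cyclic alkylidene β-keto ester. Chiral Lewis acid control is not established for this case, and an uncatalysed background addition competes. A6 dimerises readily and must be generated and used in situ. The reducing ketyl radical can also transfer an electron to the activated enone instead of adding.
- Comparison: the chosen route takes its absolute configuration from a reaction class known on cyclic enones, and it confines the demanding bond formation to an intramolecular ionic step with a forced stereochemical outcome. A5 is kept as the intermediate of a fallback.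

Key step: step 4

Remark: the ferrocenyl diphosphine enantiomer named in step 1 is assumed to induce the 3R configuration; if the sense of induction is the opposite, the mirror-image ligand is used and nothing else changes.

## Route

Step 1
Reactants: 1 2-methylcyclopent-2-en-1-one; 2 isopropenylmagnesium bromide
Product: 3 (3R)-2-methyl-3-(prop-1-en-2-yl)cyclopentan-1-one (C2 epimers, trans-(2S,3R) expected to predominate)
Conditions: CuBr·SMe2 (5 mol %), (R)-1-[(SP)-2-(diphenylphosphino)ferrocenyl]ethyldicyclohexylphosphine (6 mol %), t-BuOMe, −78 °C; aq. NH4Cl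
Reagents that add atoms: none
Why: Copper-catalysed asymmetric conjugate addition of a Grignard reagent to a cyclic enone; the phosphine-bound alkenylcopper species adds to C3 of 1 and the magnesium enolate is protonated on work-up. The ligand fixes the face of attack and so sets C8 of the target (3R in 3); the C2 epimer mixture is harmless because that carbon is enolised again in step 4.

Step 2
Reactants: 3 (3R)-2-methyl-3-(prop-1-en-2-yl)cyclopentan-1-one
Product: 4 (3R)-3-(2-hydroxypropan-2-yl)-2-methylcyclopentan-1-one (C2 epimers)
Conditions: Co(acac)2 (20 mol %), PhSiH3, O2 (1 atm), THF, rt; aq. Na2S2O3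
Reagents that add atoms: dioxygen, O=O
Why: Mukaiyama hydration; a cobalt hydride transfers a hydrogen atom to the terminal carbon of the 1,1-disubstituted alkene, the tertiary radical is trapped by O2 and the peroxide is reduced to the Markovnikov tertiary alcohol. The ketone and the stereocentre at C3 are not involved.

Step 3
Reactants: 4 (3R)-3-(2-hydroxypropan-2-yl)-2-methylcyclopentan-1-one; 5 1,1'-carbonyldiimidazole
Product: 6 2-[(1R)-2-methyl-3-oxocyclopentyl]propan-2-yl 1H-imidazole-1-carboxylate (C2 epimers of the ring)
Conditions: 5 (1.5 equiv), DBU (10 mol %), MeCN, 50 °C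
Reagents that add atoms: none
Why: Acyl transfer from carbonyldiimidazole to the tertiary hydroxyl under amidine catalysis gives the mixed imidazole carboxylate; tertiary alcohols react slowly but cleanly on warming. Epimerisation next to the ketone is irrelevant.

Step 4
Reactants: 6 2-[(1R)-2-methyl-3-oxocyclopentyl]propan-2-yl 1H-imidazole-1-carboxylate
Product: 8 (3aR,6aR)-3,3,6a-trimethyltetrahydro-1H-cyclopenta[c]furan-1,6(6aH)-dione (cis-fused rings B and C), via sodium enolate 7 (not isolated)
Conditions: NaH (2.2 equiv), THF (0.02 M), 0 → 40 °C; AcOH, 0 °C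
Reagents that add atoms: none
Why: NaH deprotonates the ketone slowly, so unreacted ketone shuttles protons, the two enolates equilibrate and the more substituted C15 enolate 7 predominates; its carbon adds to the carbonyl of the imidazole-1-carboxylate and imidazolide is expelled, forming C13–C15. The closest known reaction type is the Dieckmann-type intramolecular C-acylation of a ketone enolate by a tethered carbonate or acyl imidazole to give an α-acyl lactone. Ring C closes in a 5-(enolexo)-exo-trig mode, which is stereoelectronically favoured. The new quaternary stereocentre C15 (C6a of 8) is controlled by C8: the tether C9–O12–C13 reaches only the enolate face on which it is attached, so only the cis-fused bicycle can form and both epimers of 6 converge. The selectivity needed is regiochemical, C15 against C6; the C6 enolate could close only a bridged six-membered lactone through a boat-like arrangement, whereas the fused five-membered closure is fast and should drain the equilibrating enolate pool (Curtin–Hammett situation). Imidazolide is a good leaving group but a poor nucleophile, so the product, which cannot be enolised at C15, should not be reopened by retro-Claisen attack at the ketone, and the acylation is downhill without product deprotonation. High dilution suppresses intermolecular acylation; the second equivalent of base only converts 8 into its C6 enolate, which is reprotonated on quenching.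

Step 5
Reactants: 9 methyl (R)-2-hydroxy-3-methylbutanoate
Product: 10 methyl (R)-2-[(tert-butyldimethylsilyl)oxy]-3-methylbutanoate
Conditions: TBSCl, imidazole, DMF, rt
Reagents that add atoms: tert-butyldimethylsilyl chloride, CC(C)(C)[Si](C)(C)Cl
Why: Standard silylation of a secondary α-hydroxy ester; the stereocentre is not touched.

Step 6
Reactants: 10 methyl (R)-2-[(tert-butyldimethylsilyl)oxy]-3-methylbutanoate
Product: 11 (R)-2-[(tert-butyldimethylsilyl)oxy]-3-methylbutanal
Conditions: i-Bu2AlH (1.1 equiv), CH2Cl2, −78 °C; aq. potassium sodium tartrate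
Reagents that add atoms: none
Why: Partial reduction of an α-silyloxy ester; the tetrahedral aluminium hemiacetal is stable at −78 °C and releases the aldehyde only on work-up. The aldehyde is used crude to avoid α-epimerisation.

Step 7
Reactants: 12 (S)-4-benzyloxazolidin-2-one; 13 3-methylbut-2-enoyl chloride
Product: 15 (S)-4-benzyl-3-(3-methylbut-2-enoyl)oxazolidin-2-one, via lithium oxazolidinide 14 (not isolated)
Conditions: n-BuLi, THF, −78 °C; then 13, −78 → 0 °C
Reagents that add atoms: none
Why: N-Acylation of the lithiated oxazolidinone by the acid chloride; the low temperature avoids deconjugation of the unsaturated acyl group.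

Step 8
Reactants: 15 (S)-4-benzyl-3-(3-methylbut-2-enoyl)oxazolidin-2-one; 11 (R)-2-[(tert-butyldimethylsilyl)oxy]-3-methylbutanal
Product: 17 (S)-4-benzyl-3-[(2S,3S,4R)-4-[(tert-butyldimethylsilyl)oxy]-3-hydroxy-5-methyl-2-(prop-1-en-2-yl)hexanoyl]oxazolidin-2-one, via boron dienolate 16 (not isolated)
Conditions: Bu2BOTf, Et3N, CH2Cl2, −78 → 0 °C; 11, −78 → 0 °C; pH 7 buffer, MeOH, H2O2, 0 °C
Reagents that add atoms: none
Why: Evans syn aldol reaction; γ-deprotonation gives the Z boron dienolate 16, which reacts at its α-carbon through a Zimmerman–Traxler chair on the face opposite the benzyl group, creating C4 and C22 of the target with the syn relationship that becomes cis on ring A. The auxiliary controls the absolute sense; the (R)-aldehyde is expected to be the matched partner (3,4-anti, Cornforth/Felkin preference of a Z enolate with an α-silyloxy aldehyde), and its stereocentre is erased in step 17.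

Step 9
Reactants: 17 aldol adduct
Product: 18 (S)-4-benzyl-3-[(2S,3S,4R)-4-[(tert-butyldimethylsilyl)oxy]-5-methyl-2-(prop-1-en-2-yl)-3-[(triethylsilyl)oxy]hexanoyl]oxazolidin-2-one
Conditions: Et3SiOTf, 2,6-lutidine, CH2Cl2, −78 → 0 °C
Reagents that add atoms: triethylsilyl trifluoromethanesulfonate, CC[Si](CC)(CC)OS(=O)(=O)C(F)(F)F
Why: Silylation of the aldol hydroxyl under non-basic conditions, which avoids retro-aldol cleavage and migration of the alkene into conjugation; the triethylsilyl ether can later be removed in the presence of the tert-butyldimethylsilyl ether.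

Step 10
Reactants: 18 triethylsilyl ether of the aldol adduct
Product: 19 (2R,3S,4R)-4-[(tert-butyldimethylsilyl)oxy]-5-methyl-2-(prop-1-en-2-yl)-3-[(triethylsilyl)oxy]hexan-1-ol
Conditions: LiBH4, MeOH (1 equiv), Et2O, 0 °C
Reagents that add atoms: none
Why: Reductive cleavage of the N-acyl oxazolidinone at the exocyclic carbonyl gives the primary alcohol and returns the auxiliary. The α-stereocentre is not epimerised under these conditions; the change of descriptor at C2 is only a change of priorities.

Step 11
Reactants: 19 primary alcohol
Product: 20 (2R,3S,4R)-4-[(tert-butyldimethylsilyl)oxy]-5-methyl-2-(prop-1-en-2-yl)-3-[(triethylsilyl)oxy]hexyl trifluoromethanesulfonate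
Conditions: Tf2O, 2,6-lutidine, CH2Cl2, −78 °C; cold filtration through silica, used at once
Reagents that add atoms: trifluoromethanesulfonic anhydride, O=S(=O)(OS(=O)(=O)C(F)(F)F)C(F)(F)F
Why: Triflation of a primary alcohol with a hindered pyridine base. The triflate is preferred to an iodide because the carbon is β-branched and its β-hydrogen is allylic, so the substitution has to run at −78 °C, where elimination is slow.

Step 12
Reactants: 8 (3aR,6aR)-3,3,6a-trimethyltetrahydro-1H-cyclopenta[c]furan-1,6(6aH)-dione; 20 primary triflate
Product: 22 (3aR,6aR)-5-[(2S,3S,4R)-4-[(tert-butyldimethylsilyl)oxy]-5-methyl-2-(prop-1-en-2-yl)-3-[(triethylsilyl)oxy]hexyl]-3,3,6a-trimethyltetrahydro-1H-cyclopenta[c]furan-1,6(6aH)-dione (both C5 epimers), via lithium enolate 21 (not isolated)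
Conditions: LiN(i-Pr)2 (1.3 equiv, with 1.3 equiv of 8), THF, −78 °C; then 20, −78 → −30 °C
Reagents that add atoms: none
Why: Enolate alkylation; C6 of the target (C5 of 8) is the only enolisable carbon of 8, so enolate 21 forms regiospecifically and displaces the primary triflate in an SN2 reaction, forming C5–C6. The configuration at the new centre is immaterial because it is enolised again in step 15.

Step 13
Reactants: 22 alkylated keto-lactone
Product: 23 (3aR,6aR)-5-[(2S,3S,4R)-4-[(tert-butyldimethylsilyl)oxy]-3-hydroxy-5-methyl-2-(prop-1-en-2-yl)hexyl]-3,3,6a-trimethyltetrahydro-1H-cyclopenta[c]furan-1,6(6aH)-dione (both C5 epimers)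
Conditions: pyridinium p-toluenesulfonate (cat.), MeOH/CH2Cl2, 0 °C
Reagents that add atoms: none
Why: Mild acid methanolysis cleaves the triethylsilyl ether much faster than the hindered tert-butyldimethylsilyl ether, freeing only the C22 hydroxyl; lactone, ketone and alkene are inert.

Step 14
Reactants: 23 secondary alcohol; 5 1,1'-carbonyldiimidazole
Product: 24 1H-imidazole-1-carboxylate of the C3′ hydroxyl of 23 (both C5 epimers)
Conditions: 5 (2 equiv), MeCN, 40 °C
Reagents that add atoms: none
Why: Acyl transfer from carbonyldiimidazole to the secondary hydroxyl, as in step 3; this places the future C19 on O21.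

Step 15
Reactants: 24 imidazole-1-carboxylate
Product: 26 (3aR,5R,5'S,6'S,6aR)-6'-[(1R)-1-[(tert-butyldimethylsilyl)oxy]-2-methylpropyl]-3,3,6a-trimethyl-5'-(prop-1-en-2-yl)tetrahydro-1H-spiro[cyclopenta[c]furan-5,3'-pyran]-1,2',6(6aH)-trione, via lithium enolate 25 (not isolated)
Conditions: LiN(SiMe3)2 (1.2 equiv), THF (0.01 M), −78 → 0 °C; AcOH
Reagents that add atoms: none
Why: Same reaction type as step 4; C6 is the only enolisable carbon, and its enolate 25 attacks the tethered imidazole-1-carboxylate in a 6-(enolexo)-exo-trig closure with loss of imidazolide, forming C6–C19 and ring A. The carbonyl should be delivered to the convex face of the cis-fused bicycle, away from ring C and the endo methyl on C9, which places C19 syn to the C15 methyl and C5 syn to ring C as in the target. Both C6 epimers of 24 converge in the planar enolate.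

Step 16
Reactants: 26 spiro bis-lactone silyl ether
Product: 27 (3aR,5R,5'S,6'S,6aR)-6'-[(1R)-1-hydroxy-2-methylpropyl]-3,3,6a-trimethyl-5'-(prop-1-en-2-yl)tetrahydro-1H-spiro[cyclopenta[c]furan-5,3'-pyran]-1,2',6(6aH)-trione
Conditions: HF·pyridine, pyridine, THF, 0 °C → rt
Reagents that add atoms: none
Why: Buffered, acidic fluoride cleaves the silyl ether without basic or nucleophilic species, so the doubly activated ketone C17 is not opened by retro-Claisen attack and the isopropenyl group is not hydrofluorinated.

Step 17
Reactants: 27 C23 carbinol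
Product: 28 (3aR,5R,5'S,6'S,6aR)-3,3,6a-trimethyl-6'-(2-methylpropanoyl)-5'-(prop-1-en-2-yl)tetrahydro-1H-spiro[cyclopenta[c]furan-5,3'-pyran]-1,2',6(6aH)-trione (CNP0216954.2)
Conditions: Dess–Martin periodinane, NaHCO3, CH2Cl2, 0 °C → rt
Reagents that add atoms: none
Why: Dess–Martin oxidation of the secondary alcohol to the ketone under buffered, near-neutral conditions, which should leave the epimerisable C22 and the cis relationship on ring A intact.

## Compound list

1 | 2-methylcyclopent-2-en-1-one | CC1=CCCC1=O | starting material
2 | isopropenylmagnesium bromide | C=C(C)[Mg]Br | starting material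
3 | (3R)-2-methyl-3-(prop-1-en-2-yl)cyclopentan-1-one (C2 epimers) | CC1C(=O)CC[C@H]1C(C)=C | intermediate
4 | (3R)-3-(2-hydroxypropan-2-yl)-2-methylcyclopentan-1-one (C2 epimers) | CC1C(=O)CC[C@H]1C(C)(C)O | intermediate
5 | 1,1'-carbonyldiimidazole | O=C(n1ccnc1)n1ccnc1 | starting material
6 | 2-[(1R)-2-methyl-3-oxocyclopentyl]propan-2-yl 1H-imidazole-1-carboxylate (C2 epimers of the ring) | CC1C(=O)CC[C@H]1C(C)(C)OC(=O)n2ccnc2 | intermediate
7 | sodium enolate of 6 towards the methyl-bearing carbon | [Na+].CC1=C([O-])CC[C@H]1C(C)(C)OC(=O)n2ccnc2 | intermediate (not isolated)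
8 | (3aR,6aR)-3,3,6a-trimethyltetrahydro-1H-cyclopenta[c]furan-1,6(6aH)-dione | O=C1CC[C@H]2C(C)(C)OC(=O)[C@@]12C | intermediate
9 | methyl (R)-2-hydroxy-3-methylbutanoate | CC(C)[C@@H](O)C(=O)OC | starting material
10 | methyl (R)-2-[(tert-butyldimethylsilyl)oxy]-3-methylbutanoate | CC(C)[C@@H](O[Si](C)(C)C(C)(C)C)C(=O)OC | intermediate
11 | (R)-2-[(tert-butyldimethylsilyl)oxy]-3-methylbutanal | CC(C)[C@@H](O[Si](C)(C)C(C)(C)C)C=O | intermediate
12 | (S)-4-benzyloxazolidin-2-one | O=C1N[C@@H](Cc2ccccc2)CO1 | starting material
13 | 3-methylbut-2-enoyl chloride | CC(C)=CC(Cl)=O | starting material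
14 | lithium (S)-4-benzyl-2-oxooxazolidin-3-ide | [Li+].O=C1[N-][C@@H](Cc2ccccc2)CO1 | intermediate (not isolated)
15 | (S)-4-benzyl-3-(3-methylbut-2-enoyl)oxazolidin-2-one | CC(C)=CC(=O)N1C(=O)OC[C@@H]1Cc1ccccc1 | intermediate
16 | (S)-4-benzyl-3-[(1Z)-1-[(dibutylboranyl)oxy]-3-methylbuta-1,3-dien-1-yl]oxazolidin-2-one | C=C(C)/C=C(\OB(CCCC)CCCC)N1C(=O)OC[C@@H]1Cc1ccccc1 | intermediate (not isolated)
17 | (S)-4-benzyl-3-[(2S,3S,4R)-4-[(tert-butyldimethylsilyl)oxy]-3-hydroxy-5-methyl-2-(prop-1-en-2-yl)hexanoyl]oxazolidin-2-one | C=C(C)[C@@H]([C@H](O)[C@H](O[Si](C)(C)C(C)(C)C)C(C)C)C(=O)N1C(=O)OC[C@@H]1Cc1ccccc1 | intermediate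
18 | (S)-4-benzyl-3-[(2S,3S,4R)-4-[(tert-butyldimethylsilyl)oxy]-5-methyl-2-(prop-1-en-2-yl)-3-[(triethylsilyl)oxy]hexanoyl]oxazolidin-2-one | C=C(C)[C@@H]([C@H](O[Si](CC)(CC)CC)[C@H](O[Si](C)(C)C(C)(C)C)C(C)C)C(=O)N1C(=O)OC[C@@H]1Cc1ccccc1 | intermediate
19 | (2R,3S,4R)-4-[(tert-butyldimethylsilyl)oxy]-5-methyl-2-(prop-1-en-2-yl)-3-[(triethylsilyl)oxy]hexan-1-ol | C=C(C)[C@@H]([C@H](O[Si](CC)(CC)CC)[C@H](O[Si](C)(C)C(C)(C)C)C(C)C)CO | intermediate
20 | (2R,3S,4R)-4-[(tert-butyldimethylsilyl)oxy]-5-methyl-2-(prop-1-en-2-yl)-3-[(triethylsilyl)oxy]hexyl trifluoromethanesulfonate | C=C(C)[C@@H]([C@H](O[Si](CC)(CC)CC)[C@H](O[Si](C)(C)C(C)(C)C)C(C)C)COS(=O)(=O)C(F)(F)F | intermediate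
21 | lithium enolate of 8 (C5=C6 of the bicycle) | [Li+].[O-]C1=CC[C@H]2C(C)(C)OC(=O)[C@@]12C | intermediate (not isolated)
22 | (3aR,6aR)-5-[(2S,3S,4R)-4-[(tert-butyldimethylsilyl)oxy]-5-methyl-2-(prop-1-en-2-yl)-3-[(triethylsilyl)oxy]hexyl]-3,3,6a-trimethyltetrahydro-1H-cyclopenta[c]furan-1,6(6aH)-dione (both C5 epimers) | C=C(C)[C@@H]([C@H](O[Si](CC)(CC)CC)[C@H](O[Si](C)(C)C(C)(C)C)C(C)C)CC1C[C@H]2C(C)(C)OC(=O)[C@@]2(C)C1=O | intermediate
23 | (3aR,6aR)-5-[(2S,3S,4R)-4-[(tert-butyldimethylsilyl)oxy]-3-hydroxy-5-methyl-2-(prop-1-en-2-yl)hexyl]-3,3,6a-trimethyltetrahydro-1H-cyclopenta[c]furan-1,6(6aH)-dione (both C5 epimers) | C=C(C)[C@@H]([C@H](O)[C@H](O[Si](C)(C)C(C)(C)C)C(C)C)CC1C[C@H]2C(C)(C)OC(=O)[C@@]2(C)C1=O | intermediate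
24 | 1H-imidazole-1-carboxylate of the C3′ hydroxyl of 23 (both C5 epimers) | C=C(C)[C@@H]([C@H](OC(=O)n1ccnc1)[C@H](O[Si](C)(C)C(C)(C)C)C(C)C)CC1C[C@H]2C(C)(C)OC(=O)[C@@]2(C)C1=O | intermediate
25 | lithium enolate of 24 at the side-chain-bearing ring carbon | C=C(C)[C@@H]([C@H](OC(=O)n1ccnc1)[C@H](O[Si](C)(C)C(C)(C)C)C(C)C)CC=1C[C@H]2C(C)(C)OC(=O)[C@@]2(C)C=1[O-].[Li+] | intermediate (not isolated)
26 | (3aR,5R,5'S,6'S,6aR)-6'-[(1R)-1-[(tert-butyldimethylsilyl)oxy]-2-methylpropyl]-3,3,6a-trimethyl-5'-(prop-1-en-2-yl)tetrahydro-1H-spiro[cyclopenta[c]furan-5,3'-pyran]-1,2',6(6aH)-trione | C=C(C)[C@@H]1C[C@]2(C[C@H]3C(C)(C)OC(=O)[C@@]3(C)C2=O)C(=O)O[C@@H]1[C@H](O[Si](C)(C)C(C)(C)C)C(C)C | intermediate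
27 | (3aR,5R,5'S,6'S,6aR)-6'-[(1R)-1-hydroxy-2-methylpropyl]-3,3,6a-trimethyl-5'-(prop-1-en-2-yl)tetrahydro-1H-spiro[cyclopenta[c]furan-5,3'-pyran]-1,2',6(6aH)-trione | C=C(C)[C@@H]1C[C@]2(C[C@H]3C(C)(C)OC(=O)[C@@]3(C)C2=O)C(=O)O[C@@H]1[C@H](O)C(C)C | intermediate
28 | (3aR,5R,5'S,6'S,6aR)-3,3,6a-trimethyl-6'-(2-methylpropanoyl)-5'-(prop-1-en-2-yl)tetrahydro-1H-spiro[cyclopenta[c]furan-5,3'-pyran]-1,2',6(6aH)-trione (CNP0216954.2) | C=C(C)[C@@H]1C[C@]2(C[C@H]3C(C)(C)OC(=O)[C@@]3(C)C2=O)C(=O)O[C@@H]1C(=O)C(C)C | target

## Step count and least certain steps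

Total step count: 17. Longest linear sequence: 12 steps (9 → 28 through steps 5, 6 and 8–17); the bicyclic branch from 1 joins after 4 steps.

**Step 4 (key step).** Reaction through the less substituted C6 enolate, leading to bridged acylation, is the most likely failure, because this enolate is kinetically more accessible and the more substituted carbon is hindered by the neighbouring quaternary C9. Intermolecular acylation and slow enolate equilibration would add to it. Fallback: ring C is closed at a carbon that still bears a hydrogen and the methyl group is introduced afterwards. It sets out from 2, which is added under the catalysis of step 1 to commercial cyclopent-2-en-1-one to give (R)-3-(prop-1-en-2-yl)cyclopentan-1-one F1. Mukaiyama hydration as in step 2 gives (R)-3-(2-hydroxypropan-2-yl)cyclopentan-1-one F2, and 5 converts it into 2-[(1R)-3-oxocyclopentyl]propan-2-yl 1H-imidazole-1-carboxylate F3. NaH in THF then closes (3aR,6aR)-3,3-dimethyltetrahydro-1H-cyclopenta[c]furan-1,6(6aH)-dione F4 (the compound labelled A5 above). Its acidic C–H between the two carbonyl groups is removed as it forms, which makes the fused isomer the thermodynamic sink. C-Methylation of F4 with MeI and K2CO3 in acetone can only occur with cis fusion and returns to the route at 8.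

**Step 12.** Elimination at the allylic C4–H of the triflate, cyclisation of the triflate onto the C23 silyl ether oxygen, O-alkylation, and proton transfer followed by double alkylation can all compete, because the electrophilic carbon is β-branched. Fallback: the C5–C6 bond is made by carbonyl addition instead of substitution. It sets out from 19 and 8. Dess–Martin oxidation of 19 gives (2S,3S,4R)-4-[(tert-butyldimethylsilyl)oxy]-5-methyl-2-(prop-1-en-2-yl)-3-[(triethylsilyl)oxy]hexanal F5. Addition of enolate 21 at −78 °C gives the β-hydroxy ketone F6 as a mixture of isomers. Dehydration with (methoxycarbonylsulfamoyl)triethylammonium hydroxide inner salt gives the alkylidene ketone F7, and conjugate reduction with [(Ph3P)CuH]6 returns to the route at 22.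

**Step 15.** Poor facial selectivity at C6, with C19 delivered to the concave face, would give the C6 epimer of 26, because the closing ring must pass the C15 methyl on the convex face. Opening of the doubly activated ketone by imidazolide during a slow closure is a second possibility. Fallback: the order of the two bond formations at C6 is inverted, so that C5 rather than C19 enters on the preferred face. It sets out from 17 and 8. LiBH4 converts 17 into (2R,3S,4R)-4-[(tert-butyldimethylsilyl)oxy]-5-methyl-2-(prop-1-en-2-yl)hexane-1,3-diol F8. Selective iodination of the primary hydroxyl (I2, PPh3, imidazole) gives the iodo alcohol F9, and 5 gives its imidazole-1-carboxylate F10. Intermolecular C-acylation of enolate 21 by F10 gives the β-keto ester F11. Intramolecular alkylation of its stabilised enolate (Cs2CO3, MeCN) closes ring A and returns to the route at 26.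

**Step 1.** Insufficient enantioselectivity is the main risk, since alkenyl Grignard reagents and five-membered α-substituted enones are demanding partners for copper catalysis; competing 1,2-addition is a lesser one. Fallback: a stoichiometric sulfoxide auxiliary replaces the catalyst. It sets out from 2, which is added to the zinc dibromide chelate of the known (S)-2-(p-tolylsulfinyl)cyclopent-2-en-1-one F12 (ZnBr2, THF, −78 °C); the chelate model predicts attack on the face that leads to 3R. The resulting enolate is methylated in the same flask with MeI to give 2-methyl-3-(prop-1-en-2-yl)-2-[(S)-p-tolylsulfinyl]cyclopentan-1-one F13, whose C3 has the spatial arrangement of 3. Reductive desulfinylation with aluminium amalgam returns to the route at 3.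

**Step 8.** Isomerisation of the dienolate or of the product into conjugation, reaction at the γ-carbon, partial racemisation of aldehyde 11, or a mismatched pairing that erodes the diastereoselectivity may occur. Fallback: the C4–C22 bond is made by allylation under substrate control. It sets out from 11, which is treated with CrCl2 and the allylic bromide (E)-1-bromo-4-[(4-methoxybenzyl)oxy]-2-methylbut-2-ene F14 (Nozaki–Hiyama–Kishi allylation). The divalent chromium reagent adds through its γ-carbon in an anti-selective chair, with Felkin control from C23, to give the homoallylic alcohol F15. Silylation with Et3SiOTf gives F16, and oxidative removal of the 4-methoxybenzyl group with DDQ returns to the route at 19.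

## Further compounds

F1 | step 4 | (R)-3-(prop-1-en-2-yl)cyclopentan-1-one | O=C1CC[C@H](C1)C(C)=C
F2 | step 4 | (R)-3-(2-hydroxypropan-2-yl)cyclopentan-1-one | O=C1CC[C@H](C1)C(C)(C)O
F3 | step 4 | 2-[(1R)-3-oxocyclopentyl]propan-2-yl 1H-imidazole-1-carboxylate | O=C1CC[C@H](C1)C(C)(C)OC(=O)n1ccnc1
F4 | step 4 | (3aR,6aR)-3,3-dimethyltetrahydro-1H-cyclopenta[c]furan-1,6(6aH)-dione | O=C1CC[C@H]2C(C)(C)OC(=O)[C@@H]12
F5 | step 12 | (2S,3S,4R)-4-[(tert-butyldimethylsilyl)oxy]-5-methyl-2-(prop-1-en-2-yl)-3-[(triethylsilyl)oxy]hexanal | C=C(C)[C@@H]([C@H](O[Si](CC)(CC)CC)[C@H](O[Si](C)(C)C(C)(C)C)C(C)C)C=O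
F6 | step 12 | aldol adduct of 8 and F5 (β-hydroxy ketone, mixture of carbinol and ring C5 epimers) | C=C(C)[C@@H]([C@H](O[Si](CC)(CC)CC)[C@H](O[Si](C)(C)C(C)(C)C)C(C)C)C(O)C1C[C@H]2C(C)(C)OC(=O)[C@@]2(C)C1=O
F7 | step 12 | 5-alkylidene derivative of 8 from dehydration of F6 (alkene isomers) | C=C(C)[C@@H]([C@H](O[Si](CC)(CC)CC)[C@H](O[Si](C)(C)C(C)(C)C)C(C)C)C=C1C[C@H]2C(C)(C)OC(=O)[C@@]2(C)C1=O
F8 | step 15 | (2R,3S,4R)-4-[(tert-butyldimethylsilyl)oxy]-5-methyl-2-(prop-1-en-2-yl)hexane-1,3-diol | C=C(C)[C@@H]([C@H](O)[C@H](O[Si](C)(C)C(C)(C)C)C(C)C)CO
F9 | step 15 | primary iodide of F8 (secondary hydroxyl free) | C=C(C)[C@@H]([C@H](O)[C@H](O[Si](C)(C)C(C)(C)C)C(C)C)CI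
F10 | step 15 | 1H-imidazole-1-carboxylate of F9 | C=C(C)[C@@H]([C@H](OC(=O)n1ccnc1)[C@H](O[Si](C)(C)C(C)(C)C)C(C)C)CI
F11 | step 15 | β-keto ester from C-acylation of 8 at C5 by F10 (C5 epimers) | C=C(C)[C@@H]([C@H](OC(=O)C1C[C@H]2C(C)(C)OC(=O)[C@@]2(C)C1=O)[C@H](O[Si](C)(C)C(C)(C)C)C(C)C)CI
F12 | step 1 | (S)-2-(p-tolylsulfinyl)cyclopent-2-en-1-one | Cc1ccc(cc1)[S@](=O)C1=CCCC1=O
F13 | step 1 | 2-methyl-3-(prop-1-en-2-yl)-2-[(S)-p-tolylsulfinyl]cyclopentan-1-one (C3 as in 3, formally 3S here; C2 epimers) | Cc1ccc(cc1)[S@](=O)C1(C)[C@H](C(C)=C)CCC1=O
F14 | step 8 | (E)-1-bromo-4-[(4-methoxybenzyl)oxy]-2-methylbut-2-ene | COc1ccc(COC/C=C(C)/CBr)cc1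
F15 | step 8 | (2R,3S,4R)-4-[(tert-butyldimethylsilyl)oxy]-1-[(4-methoxybenzyl)oxy]-5-methyl-2-(prop-1-en-2-yl)hexan-3-ol | C=C(C)[C@@H]([C@H](O)[C@H](O[Si](C)(C)C(C)(C)C)C(C)C)COCc1ccc(OC)cc1
F16 | step 8 | triethylsilyl ether of F15 | C=C(C)[C@@H]([C@H](O[Si](CC)(CC)CC)[C@H](O[Si](C)(C)C(C)(C)C)C(C)C)COCc1ccc(OC)cc1
A1 | alternative 1 | ring A lactone, cis-5-(prop-1-en-2-yl)-6-[1-(tert-butyldimethylsilyloxy)-2-methylpropyl]tetrahydro-2H-pyran-2-one | C=C(C)[C@@H]1CCC(=O)O[C@@H]1[C@@H](O[Si](C)(C)C(C)(C)C)C(C)C
A2 | alternative 1 | cis-2-[1-(tert-butyldimethylsilyloxy)-2-methylpropyl]-3-(prop-1-en-2-yl)cyclopentan-1-one | C=C(C)[C@@H]1CCC(=O)[C@@H]1[C@@H](O[Si](C)(C)C(C)(C)C)C(C)C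
A3 | alternative 2 | target with the C23 ketone as its 1,3-dioxolane | C=C(C)[C@@H]1C[C@]2(C[C@H]3C(C)(C)OC(=O)[C@@]3(C)C2=O)C(=O)O[C@@H]1C4(OCCO4)C(C)C
A4 | alternative 2 | ring A lactone bearing at C6 a prenyl group and a 3-methoxy-2-methyl-3-oxopropanoyl group, C23 as 1,3-dioxolane | C=C(C)[C@@H]1C[C@@](CC=C(C)C)(C(=O)C(C)C(=O)OC)C(=O)O[C@@H]1C2(OCCO2)C(C)C
A5 | alternative 3 | (3aR,6aR)-3,3-dimethyltetrahydro-1H-cyclopenta[c]furan-1,6(6aH)-dione | O=C1CC[C@H]2C(C)(C)OC(=O)[C@@H]12
A6 | alternative 3 | methyl 5-oxocyclopent-1-ene-1-carboxylate | COC(=O)C1=CCCC1=O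
A7 | alternative 3 | propan-2-ol | CC(C)O
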